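The runs were generated by integration on assumed constants; the scatter is artificial.

Wednesday's run gave two readings that do not seem to go together. Its nucleophile could take 60.0 % of the electrophile charged, yet at 30.0 min 69.2 % of that electrophile had gone, while the target read 48.4 %.

| flask | electrophile | nucleophile | buffer base | buffer acid | remark | time |
|---|---|---|---|---|---|---|
| Thursday's | 0.025 M (fed, over 25 min) | 0.060 M | 0.15 M | 5 mM | run made earlier |  |
| Wednesday's | 0.10 M (fed, over 25 min) | 0.060 M | 0.15 M | 5 mM | run made earlier |  |
| flask | 0.050 M (fed, over 25 min) | 0.0600 M | 0.150 M | 5.00 mM |  | 50 min |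

| run | time / min | electrophile / % | target / % |
|---|---|---|---|
| Thursday's | 2.50 | 5.4 | 5.3 |
| Thursday's | 4.00 | 7.1 | 11.2 |
| Thursday's | 6.00 | 6.7 | 16.5 |
| Thursday's | 8.00 | 8.1 | 23.2 |
| Thursday's | 12.0 | 7.4 | 38.3 |
| Thursday's | 20.0 | 9.3 | 66.7 |
| Thursday's | 30.0 | 2.5 | 93.1 |
| Wednesday's | 4.00 | 7.0 | 6.6 |
| Wednesday's | 8.00 | 9.1 | 23.1 |
| Wednesday's | 12.0 | 10.9 | 32.2 |
| Wednesday's | 15.0 | 15.9 | 40.6 |
| Wednesday's | 20.0 | 22.0 | 49.1 |
| Wednesday's | 25.0 | 35.1 | 50.6 |
| Wednesday's | 30.0 | 30.8 | 48.4 |

(each reading ± 1 percentage point)

- part of the electrophile that has reacted at 50 min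
- pH of the solution at 50 min

- the earlier runs do not show the pH; that part of a forecast is a guess
- percentages count the whole charge, also what has not yet gone in

I cleared this up by reckoning both gaps. The electrophile went 9.2 percentage points beyond that share and the target stayed 12 points under it, so I read a second route that uses electrophile without nucleophile and costs target.

The new flask has 1.20 of nucleophile per electrophile charged, a ratio I call the cover. It stands above the crossing at one, so I took electrophile as the limiting reagent, with about 16.7 % of the nucleophile to remain.

For the tail I used Thursday's run, whose electrophile read 7.4 % at 12.0 min under the steady feed. Balancing that feed against use by the remaining nucleophile in that one reading, and taking the new flask's surplus of 0.0100 M as a pseudo-first-order floor, I estimated a time constant of 9.33 min for the electrophile in the new flask. By that estimate, the 25.0 min after the feed should cut the electrophile by a factor of about 14.6. The readings show no pH, so I reckoned none.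

The forecast gave 96 % reacted and pH 7.3, saying of the buffer “so I guess phosphate-like”.

The flask gave 99.6 % reacted, within the forecast's tolerance, and pH 9.29, above the forecast.

    electrophile + target → side product (k = 0.00805 M⁻¹ s⁻¹)
    electrophile + nucleophile → acid + target + leaving group (k = 0.148 M⁻¹ s⁻¹)
    buffer acid ⇌ buffer base + acid, settled at all times (K = 1.00 × 10⁻⁹ M)
    protonated nucleophile ⇌ nucleophile + acid, settled at all times (K = 3.20 × 10⁻⁵ M)

In the flask at 14.7 min, the nucleophile step used electrophile 29 times as fast as the step with target, the half-lives of electrophile by the two steps being 2.1 min against 62 min. With its cover of 1.20, the flask at 50.0 min kept 21 % of its nucleophile, more than the 16.7 % reckoned, and 0.42 % of its electrophile. The neighbour with 0.036 M of nucleophile has a cover of 0.720, below the crossing; its reacted part of 83.5 % lies 11 points beyond that cover, and 16.5 % of its electrophile remains.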